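Ring C is disconnected at the O1–C8a aryl ether bond. The feature exploited is that O1 is bonded to C8a, the ring A neighbour of C4a, from which the C4–C3–C2 chain departs. A bromide on C8a and the C2 hydroxyl are therefore placed for a six-membered closure. One copper-catalysed intramolecular O-arylation forms this bond and ring C while leaving the C2–O bond alone. The (S) centre, set earlier by asymmetric transfer hydrogenation, is thus carried through. The precursor is the syn-(1R,3S)-1,3-diarylpropane-1,3-diol 24. It has a ring A bromide ortho to the C1 carbinol, four benzyl ethers, a free tertiary side-chain alcohol, and C4 still at the alcohol level.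

Key step: step 11

Remarks on the chemistry
- Flavanone numbering (O1, C2–C4, C4a, C5–C8, C8a, ring B C1′–C6′) is used for all intermediates. The target is (2S) (O1 > C1′ > C3 > H).
- Compounds 1, 2, 6, 9, 13 and 14 are assumed to be commercial.
- The syn-(1R,3S) diol 24 maps onto the 2,4-trans-(2S,4R) chromanol 25, because at C2 the chain partner changes from ring B to O1. C4 is erased in step 12 and is controlled only so that every intermediate is one diastereomer.
- Ring A is acylated through an arylmagnesium reagent. Friedel–Crafts conditions would ionise the tertiary alcohol and strip the benzyl ether next to the new ketone.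
- The C2 centre comes from a catalytic ketone reduction of known facial sense, because boron aldol reactions of methyl ketones are usually only moderately enantioselective.
- Compound 24 is used as the free triol, because geometry alone singles out the C2 hydroxyl.

Step 1
Reactants: 1 4-bromo-2,6-difluorobenzaldehyde; 2 benzyl alcohol
Product: 5 2,6-bis(benzyloxy)-4-bromobenzaldehyde, via sodium benzyloxide 3 (not isolated), via monofluoride 4 (not isolated)
Conditions: 2 (2.3 equiv), NaH (2.3 equiv), THF, 0 °C; added to 1 in THF–DMF, 0 → 50 °C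
Reagents that add atoms: benzyl alcohol OCc1ccccc1; sodium hydride [Na+].[H-] (sodium of 3 only)
Why: Nucleophilic aromatic substitution by addition–elimination, in which both fluorides are ortho to the formyl group and leave far faster than the para bromide, so the mirror-symmetric diether should form while the future C8a bromide stays in place.

Step 2
Reactants: 5 2,6-bis(benzyloxy)-4-bromobenzaldehyde; 6 methyl (triphenylphosphoranylidene)acetate
Product: 7 methyl (2E)-3-[2,6-bis(benzyloxy)-4-bromophenyl]prop-2-enoate
Conditions: 6 (1.3 equiv), toluene, 90 °C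
Reagents that add atoms: methyl (triphenylphosphoranylidene)acetate COC(=O)C=P(c1ccccc1)(c1ccccc1)c1ccccc1
Why: Wittig olefination with a stabilised ylide, which tolerates the aryl bromide and the 2,6-disubstituted aldehyde and should give the E-enoate, whose geometry is erased in step 3.

Step 3
Reactants: 7 methyl (2E)-3-[2,6-bis(benzyloxy)-4-bromophenyl]prop-2-enoate
Product: 8 methyl 3-[2,6-bis(benzyloxy)-4-bromophenyl]propanoate
Conditions: H2 (4 bar), RhCl(PPh3)3 (5 mol %), THF–t-BuOH 1:1, 50 °C
Reagents that add atoms: none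
Why: Homogeneous hydrogenation with RhCl(PPh3)3 saturates the disubstituted enoate double bond without hydrogenolysis of the benzyl ethers or the aryl bromide, both of which heterogeneous palladium would attack.

Step 4
Reactants: 8 methyl 3-[2,6-bis(benzyloxy)-4-bromophenyl]propanoate; 9 methylmagnesium bromide
Product: 11 4-[2,6-bis(benzyloxy)-4-bromophenyl]-2-methylbutan-2-ol, via methyl ketone 10 (not isolated)
Conditions: MeMgBr (3 equiv), THF, 0 °C → rt; aq NH4Cl
Reagents that add atoms: methylmagnesium bromide C[Mg]Br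
Why: Double Grignard addition to the ester through ketone 10 builds the dimethylcarbinol, and methylmagnesium bromide does not exchange with an aryl bromide at this temperature.

Step 5
Reactants: 11 4-[2,6-bis(benzyloxy)-4-bromophenyl]-2-methylbutan-2-ol
Product: 12 4-[2,6-bis(benzyloxy)-4-bromo-3-iodophenyl]-2-methylbutan-2-ol
Conditions: N-iodosuccinimide (1.05 equiv), CF3CO2H (10 mol %), MeCN, 0 °C → rt, dark
Reagents that add atoms: N-iodosuccinimide O=C1CCC(=O)N1I
Why: Electrophilic aromatic iodination, in which the two free ring positions are equivalent by symmetry and each is ortho to one benzyloxy group and para to the other, so only one mono-iodide can form, with iodine on the future C4a, bromine on the future C8a and the side chain fixed at C6.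

Step 6
Reactants: 13 3,4-bis(benzyloxy)benzoic acid; 14 N-methoxy-N-methylacetamide
Product: 17 3-[3,4-bis(benzyloxy)phenyl]-N-methoxy-N-methyl-3-oxopropanamide, via lithium enolate 15 (not isolated), via acylimidazole 16 (not isolated)
Conditions: 14 (3.5 equiv), LiN(iPr)2 (3.5 equiv), THF, −78 °C; separately 13, 1,1'-carbonyldiimidazole (1.1 equiv), THF, rt; combined at −78 °C; aq NH4Cl
Reagents that add atoms: N-methoxy-N-methylacetamide CON(C)C(C)=O; 1,1'-carbonyldiimidazole O=C(n1ccnc1)n1ccnc1 (imidazolyl group of 16 only); lithium diisopropylamide [Li+].CC(C)[N-]C(C)C (lithium of 15 only)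
Why: Crossed Claisen-type C-acylation of an amide enolate by an acylimidazole, run with excess enolate because free imidazole and the acidic β-keto amide product each consume one equivalent, which also prevents a second acylation.

Step 7
Reactants: 17 3-[3,4-bis(benzyloxy)phenyl]-N-methoxy-N-methyl-3-oxopropanamide
Product: 18 (3S)-3-[3,4-bis(benzyloxy)phenyl]-3-hydroxy-N-methoxy-N-methylpropanamide
Conditions: RuCl[(S,S)-TsDPEN](p-cymene) (1 mol %), HCO2H–Et3N 5:2, CH2Cl2, 30 °C
Reagents that add atoms: none
Why: Noyori asymmetric transfer hydrogenation, in which the (S,S)-TsDPEN ruthenium hydride reduces the aryl ketone on the face fixed by the CH–π contact between p-cymene and ring B, setting the future C2 as (S) in the same sense in which acetophenone gives (S)-1-phenylethanol, while formic acid makes the hydride transfer irreversible.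

Step 8
Reactants: 18 (3S)-3-[3,4-bis(benzyloxy)phenyl]-3-hydroxy-N-methoxy-N-methylpropanamide
Product: 19 (3S)-3-[3,4-bis(benzyloxy)phenyl]-N-methoxy-N-methyl-3-[(trimethylsilyl)oxy]propanamide
Conditions: Me3SiCl (1.3 equiv), imidazole (2 equiv), CH2Cl2, 0 °C
Reagents that add atoms: chlorotrimethylsilane C[Si](C)(C)Cl
Why: Silyl ether formation masks the only acidic proton of fragment B, so that in step 9 it can neither quench the arylmagnesium reagent nor undergo retro-aldol cleavage as a magnesium aldolate.

Step 9
Reactants: 12 4-[2,6-bis(benzyloxy)-4-bromo-3-iodophenyl]-2-methylbutan-2-ol; 19 (3S)-3-[3,4-bis(benzyloxy)phenyl]-N-methoxy-N-methyl-3-[(trimethylsilyl)oxy]propanamide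
Product: 22 (3S)-1-[2,4-bis(benzyloxy)-6-bromo-3-(3-hydroxy-3-methylbutyl)phenyl]-3-[3,4-bis(benzyloxy)phenyl]-3-hydroxypropan-1-one, via arylmagnesium chloride 20 (not isolated), via silyl-protected ketone 21 (not isolated)
Conditions: 12 (1.2 equiv), iPrMgCl·LiCl (2.1 equiv per 12), THF, −20 °C; 19, −20 → 0 °C; aq NH4Cl; then 10% aq citric acid, MeOH, 0 °C
Reagents that add atoms: isopropylmagnesium chloride CC(C)[Mg]Cl (MgCl groups of 20 only)
Why: Iodine–magnesium exchange followed by Weinreb ketone synthesis, in which exchange is much faster at the iodide than at the bromide, the ortho-bromoarylmagnesium species resists aryne formation below 0 °C, addition stops at the chelated tetrahedral adduct, and the mildly acidic work-up releases the ketone and cleaves the labile trimethylsilyl ether without touching the C3 stereocentre.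

Step 10
Reactants: 22 (3S)-1-[2,4-bis(benzyloxy)-6-bromo-3-(3-hydroxy-3-methylbutyl)phenyl]-3-[3,4-bis(benzyloxy)phenyl]-3-hydroxypropan-1-one
Product: 24 (1R,3S)-1-[2,4-bis(benzyloxy)-6-bromo-3-(3-hydroxy-3-methylbutyl)phenyl]-3-[3,4-bis(benzyloxy)phenyl]propane-1,3-diol (syn), via diethylboron chelate 23 (not isolated)
Conditions: Et2BOMe (1.5 equiv), THF–MeOH 4:1, −78 °C; NaBH4 (1.5 equiv), −78 → −40 °C; aq NH4Cl; MeOH co-evaporation
Reagents that add atoms: diethyl(methoxy)borane CCB(CC)OC (Et2B group of 23 only)
Why: Narasaka–Prasad reduction, in which Et2BOMe ties the C3 hydroxyl and the ketone into the six-membered chelate 23 with ring B pseudoequatorial and external borohydride attacks axially through a chair-like path, so the new C1 carbinol (future C4) is set 1,3-syn to the existing (S) centre, which corresponds to (1R,3S).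

Step 11
Reactants: 24 (1R,3S)-1-[2,4-bis(benzyloxy)-6-bromo-3-(3-hydroxy-3-methylbutyl)phenyl]-3-[3,4-bis(benzyloxy)phenyl]propane-1,3-diol
Product: 25 (2S,4R)-5,7-bis(benzyloxy)-2-[3,4-bis(benzyloxy)phenyl]-6-(3-hydroxy-3-methylbutyl)-3,4-dihydro-2H-chromen-4-ol (2,4-trans)
Conditions: CuI (10 mol %), 3,4,7,8-tetramethyl-1,10-phenanthroline (20 mol %), Cs2CO3 (2 equiv), 4 Å molecular sieves, toluene, 110 °C, argon
Reagents that add atoms: none
Why: Carbonate deprotonates the C2 carbinol, the alkoxide binds phenanthroline-ligated monovalent copper, the C8a–Br bond adds oxidatively to give a seven-membered cupracycle at the trivalent stage, and reductive elimination forges O1–C8a and returns monovalent copper. The closest known reaction type is the Ullmann-type copper-catalysed O-arylation of secondary aliphatic alcohols with aryl halides, whose intramolecular form is an established entry to chromans and 2-arylchromans. Ring C closes as a six-membered ring by contraction of that metallacycle, the C2–C3–C4–C4a tether holding the alkoxide next to C8a. No stereocentre is created and neither the C2–O nor the C4–O bond is cleaved, so syn-(1R,3S)-24 maps onto 2,4-trans-(2S,4R)-25, whose pseudoaxial C4 hydroxyl also avoids the peri C5 benzyloxy group. The step needs chemoselection among three hydroxyls, and geometry provides it, because the C4 hydroxyl could only close a four-membered ring and the tertiary hydroxyl hangs from C6, para to C8a, and cannot reach it; copper also has little tendency toward β-hydride elimination from the benzylic alkoxide. Holding C4 at the alcohol level removes the retro-aldol and E1cB dehydration channels that hot carbonate would open for a β-hydroxy ketone.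

Step 12
Reactants: 25 (2S,4R)-5,7-bis(benzyloxy)-2-[3,4-bis(benzyloxy)phenyl]-6-(3-hydroxy-3-methylbutyl)-3,4-dihydro-2H-chromen-4-ol
Product: 26 (2S)-5,7-bis(benzyloxy)-2-[3,4-bis(benzyloxy)phenyl]-6-(3-hydroxy-3-methylbutyl)-2,3-dihydro-4H-chromen-4-one
Conditions: Dess–Martin periodinane (1.3 equiv), pyridine (4 equiv), CH2Cl2, 0 °C → rt
Reagents that add atoms: none
Why: Dess–Martin oxidation converts the only secondary alcohol into the ketone under buffered, near-neutral conditions (the tertiary alcohol cannot be oxidised), which avoids acid ionisation at C4 and base-induced retro-oxa-Michael ring opening and so keeps C2 intact.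

Step 13
Reactants: 26 (2S)-5,7-bis(benzyloxy)-2-[3,4-bis(benzyloxy)phenyl]-6-(3-hydroxy-3-methylbutyl)-2,3-dihydro-4H-chromen-4-one
Product: 27 (2S)-2-(3,4-dihydroxyphenyl)-5,7-dihydroxy-6-(3-hydroxy-3-methylbutyl)-2,3-dihydro-4H-chromen-4-one (target)
Conditions: H2 (1 atm), 10% Pd/C, EtOAc–MeOH 4:1, rt
Reagents that add atoms: none
Why: Catalytic hydrogenolysis cleaves all four aryl benzyl ethers under neutral conditions, a standard closing step for flavanones that should spare the aryl ketone (hydrogen-bonded to the freed C5 hydroxyl), the tertiary alcohol and the C2–O1 bond at one atmosphere, while the absence of base prevents racemisation of C2 through the open chalcone.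

Compound list
1 | 4-bromo-2,6-difluorobenzaldehyde | O=Cc1c(F)cc(Br)cc1F | starting material
2 | benzyl alcohol | OCc1ccccc1 | starting material
3 | sodium benzyloxide | [Na+].[O-]Cc1ccccc1 | intermediate
4 | 2-(benzyloxy)-4-bromo-6-fluorobenzaldehyde | O=Cc1c(F)cc(Br)cc1OCc1ccccc1 | intermediate
5 | 2,6-bis(benzyloxy)-4-bromobenzaldehyde | O=Cc1c(OCc2ccccc2)cc(Br)cc1OCc1ccccc1 | intermediate
6 | methyl (triphenylphosphoranylidene)acetate | COC(=O)C=P(c1ccccc1)(c1ccccc1)c1ccccc1 | starting material
7 | methyl (2E)-3-[2,6-bis(benzyloxy)-4-bromophenyl]prop-2-enoate | COC(=O)/C=C/c1c(OCc2ccccc2)cc(Br)cc1OCc1ccccc1 | intermediate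
8 | methyl 3-[2,6-bis(benzyloxy)-4-bromophenyl]propanoate | COC(=O)CCc1c(OCc2ccccc2)cc(Br)cc1OCc1ccccc1 | intermediate
9 | methylmagnesium bromide | C[Mg]Br | starting material
10 | 4-[2,6-bis(benzyloxy)-4-bromophenyl]butan-2-one | CC(=O)CCc1c(OCc2ccccc2)cc(Br)cc1OCc1ccccc1 | intermediate
11 | 4-[2,6-bis(benzyloxy)-4-bromophenyl]-2-methylbutan-2-ol | CC(C)(O)CCc1c(OCc2ccccc2)cc(Br)cc1OCc1ccccc1 | intermediate
12 | 4-[2,6-bis(benzyloxy)-4-bromo-3-iodophenyl]-2-methylbutan-2-ol | CC(C)(O)CCc1c(OCc2ccccc2)cc(Br)c(I)c1OCc1ccccc1 | intermediate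
13 | 3,4-bis(benzyloxy)benzoic acid | OC(=O)c1ccc(OCc2ccccc2)c(OCc2ccccc2)c1 | starting material
14 | N-methoxy-N-methylacetamide | CON(C)C(C)=O | starting material
15 | lithium enolate of N-methoxy-N-methylacetamide | [Li+].C=C([O-])N(C)OC | intermediate
16 | [3,4-bis(benzyloxy)phenyl](1H-imidazol-1-yl)methanone | O=C(c1ccc(OCc2ccccc2)c(OCc2ccccc2)c1)n1ccnc1 | intermediate
17 | 3-[3,4-bis(benzyloxy)phenyl]-N-methoxy-N-methyl-3-oxopropanamide | CON(C)C(=O)CC(=O)c1ccc(OCc2ccccc2)c(OCc2ccccc2)c1 | intermediate
18 | (3S)-3-[3,4-bis(benzyloxy)phenyl]-3-hydroxy-N-methoxy-N-methylpropanamide | CON(C)C(=O)C[C@H](O)c1ccc(OCc2ccccc2)c(OCc2ccccc2)c1 | intermediate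
19 | (3S)-3-[3,4-bis(benzyloxy)phenyl]-N-methoxy-N-methyl-3-[(trimethylsilyl)oxy]propanamide | CON(C)C(=O)C[C@H](O[Si](C)(C)C)c1ccc(OCc2ccccc2)c(OCc2ccccc2)c1 | intermediate
20 | {2,4-bis(benzyloxy)-6-bromo-3-[3-(chloromagnesiooxy)-3-methylbutyl]phenyl}magnesium chloride | CC(C)(O[Mg]Cl)CCc1c(OCc2ccccc2)cc(Br)c([Mg]Cl)c1OCc1ccccc1 | intermediate
21 | (3S)-1-[2,4-bis(benzyloxy)-6-bromo-3-(3-hydroxy-3-methylbutyl)phenyl]-3-[3,4-bis(benzyloxy)phenyl]-3-[(trimethylsilyl)oxy]propan-1-one | CC(C)(O)CCc1c(OCc2ccccc2)cc(Br)c(c1OCc1ccccc1)C(=O)C[C@H](O[Si](C)(C)C)c1ccc(OCc2ccccc2)c(OCc2ccccc2)c1 | intermediate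
22 | (3S)-1-[2,4-bis(benzyloxy)-6-bromo-3-(3-hydroxy-3-methylbutyl)phenyl]-3-[3,4-bis(benzyloxy)phenyl]-3-hydroxypropan-1-one | CC(C)(O)CCc1c(OCc2ccccc2)cc(Br)c(c1OCc1ccccc1)C(=O)C[C@H](O)c1ccc(OCc2ccccc2)c(OCc2ccccc2)c1 | intermediate
23 | (3S)-3-[(diethylboranyl)oxy] derivative of 22, boron chelated by the ketone oxygen | CC(C)(O)CCc1c(OCc2ccccc2)cc(Br)c(c1OCc1ccccc1)C(=O)C[C@H](OB(CC)CC)c1ccc(OCc2ccccc2)c(OCc2ccccc2)c1 | intermediate
24 | (1R,3S)-1-[2,4-bis(benzyloxy)-6-bromo-3-(3-hydroxy-3-methylbutyl)phenyl]-3-[3,4-bis(benzyloxy)phenyl]propane-1,3-diol (syn) | CC(C)(O)CCc1c(OCc3ccccc3)cc(Br)c(c1OCc1ccccc1)[C@H](O)C[C@H](O)c1ccc(OCc3ccccc3)c(OCc3ccccc3)c1 | intermediate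
25 | (2S,4R)-5,7-bis(benzyloxy)-2-[3,4-bis(benzyloxy)phenyl]-6-(3-hydroxy-3-methylbutyl)-3,4-dihydro-2H-chromen-4-ol (2,4-trans) | CC(C)(O)CCc1c(OCc3ccccc3)cc2c(c1OCc1ccccc1)[C@H](O)C[C@@H](c1ccc(OCc3ccccc3)c(OCc3ccccc3)c1)O2 | intermediate
26 | (2S)-5,7-bis(benzyloxy)-2-[3,4-bis(benzyloxy)phenyl]-6-(3-hydroxy-3-methylbutyl)-2,3-dihydro-4H-chromen-4-one | CC(C)(O)CCc1c(OCc3ccccc3)cc2c(c1OCc1ccccc1)C(=O)C[C@@H](c1ccc(OCc3ccccc3)c(OCc3ccccc3)c1)O2 | intermediate
27 | (2S)-2-(3,4-dihydroxyphenyl)-5,7-dihydroxy-6-(3-hydroxy-3-methylbutyl)-2,3-dihydro-4H-chromen-4-one | CC(C)(O)CCc1c(O)cc2c(c1O)C(=O)C[C@@H](c1ccc(O)c(O)c1)O2 | target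

Total step count: 13. Longest linear sequence: 10 steps (1–5, then 9–13). Fragment B takes 3 steps (6–8) in parallel.

Steps most likely to fail

Step 11. Oxidative addition at the ortho-branched bromide may be slow. Protodebromination, or sequestration of copper by the 1,3-diolate, could then take over. The fallback makes the same O1–C8a bond by elimination–addition instead of cross-coupling. It sets out from 24 and comes back at 25.
- Excess lithium 2,2,6,6-tetramethylpiperidide (THF, −78 °C) removes the three hydroxyl protons and the ring A proton flanked by bromine and benzyloxy (future C8).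
- On warming, bromide is lost to give the C8–C8a aryne F1.
- The tethered C2 alkoxide adds at C8a. This is the aryne carbon distal to the C7 benzyloxy group, as the inductive rule for 3-alkoxyarynes requires, and the only one that gives a six-membered ring.
- Protonation of the C8 aryl anion gives 25 with C2 and C4 untouched.

Step 9. Addition of the doubly ortho-substituted arylmagnesium reagent to the amide may be sluggish. Warming would then lead to loss of magnesium halide (aryne formation) or to enolisation of the amide. The fallback uses a much more electrophilic carbonyl partner. It sets out from 19 and 12 and comes back at 21.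
- Compound 19 is reduced with iBu2AlH (toluene, −78 °C) to (3S)-3-[3,4-bis(benzyloxy)phenyl]-3-[(trimethylsilyl)oxy]propanal F2.
- Reagent 20, made from 12 as before, adds at −40 °C to give the C1-epimeric carbinol F3.
- Pyridine-buffered Dess–Martin oxidation erases the new centre and gives 21, which the citric acid treatment converts into 22.

Step 3. Hydrogen uptake at the hindered E-enoate may be slow, and forcing conditions could start hydrogenolysis of the aryl bromide. The fallback avoids any alkene hydrogenation. It sets out from 5 and comes back at 8.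
- Compound 5 is heated with Meldrum's acid in HCO2H–Et3N at 95 °C.
- Knoevenagel condensation gives the arylidene Meldrum's acid F4.
- Formate transfers hydride to the β-carbon of F4 to give the benzyl Meldrum's acid F5.
- Hydrolysis and decarboxylation in the same pot give 3-[2,6-bis(benzyloxy)-4-bromophenyl]propanoic acid F6.
- Fischer esterification (MeOH, cat. H2SO4, reflux) then gives 8.

Further compounds
F1 | step 11 | aryne from 24 by loss of HBr across the future C8–C8a bond | CC(C)(O)CCC1=C(OCc2ccccc2)C#CC([C@H](O)C[C@H](O)c2ccc(OCc3ccccc3)c(OCc3ccccc3)c2)=C1OCc1ccccc1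
F2 | step 9 | (3S)-3-[3,4-bis(benzyloxy)phenyl]-3-[(trimethylsilyl)oxy]propanal | O=CC[C@H](O[Si](C)(C)C)c1ccc(OCc2ccccc2)c(OCc2ccccc2)c1
F3 | step 9 | (3S)-1-[2,4-bis(benzyloxy)-6-bromo-3-(3-hydroxy-3-methylbutyl)phenyl]-3-[3,4-bis(benzyloxy)phenyl]-3-[(trimethylsilyl)oxy]propan-1-ol, both C1 epimers | CC(C)(O)CCc1c(OCc2ccccc2)cc(Br)c(c1OCc1ccccc1)C(O)C[C@H](O[Si](C)(C)C)c1ccc(OCc2ccccc2)c(OCc2ccccc2)c1
F4 | step 3 | 5-{[2,6-bis(benzyloxy)-4-bromophenyl]methylidene}-2,2-dimethyl-1,3-dioxane-4,6-dione | CC1(C)OC(=O)C(=Cc2c(OCc3ccccc3)cc(Br)cc2OCc2ccccc2)C(=O)O1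
F5 | step 3 | 5-{[2,6-bis(benzyloxy)-4-bromophenyl]methyl}-2,2-dimethyl-1,3-dioxane-4,6-dione | CC1(C)OC(=O)C(Cc2c(OCc3ccccc3)cc(Br)cc2OCc2ccccc2)C(=O)O1
F6 | step 3 | 3-[2,6-bis(benzyloxy)-4-bromophenyl]propanoic acid | OC(=O)CCc1c(OCc2ccccc2)cc(Br)cc1OCc1ccccc1
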